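The vessels took the same charges of starting complex, incoming ligand and protic impurity, and differed in how these went in.

in all of them: protic impurity 10.0 mM; time 30 min
- oak: starting complex 0.020 M; incoming ligand 0.0600 M; everything together at the start
- birch: starting complex 0.020 M; incoming ligand 0.0600 M (fed, over 12 min); all else is in the flask from the start; the feed brings no volume worth counting
- elm: starting complex 0.020 M (fed, over 12 min); incoming ligand 0.0600 M; all else is in the flask from the start; the feed brings no volume worth counting

* the flask that comes out highest in share of complex with three exchanged in complex with three exchanged plus complex with four exchanged, or "all alike" when all lie within 1.5 percentage points (oak / birch / elm / all alike)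
* share of complex with three exchanged in complex with three exchanged plus complex with four exchanged at the end, oak
* share of complex with three exchanged in complex with three exchanged plus complex with four exchanged at the end, birch
* share of complex with three exchanged in complex with three exchanged plus complex with four exchanged at the end, elm

- a species is counted by the starting complex in it: one homo dimer counts as two
- for a step with 2 of a species take k times the square, and two of it per event
- run time (oak): 30 min

    starting complex + incoming ligand ⇌ leaving ligand + complex with one exchanged (K1 = 0.98, k1 = 0.140 L mol⁻¹ s⁻¹)
    complex with one exchanged + incoming ligand ⇌ leaving ligand + complex with two exchanged (K2 = 11, k2 = 0.0142 L mol⁻¹ s⁻¹)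
    complex with three exchanged + incoming ligand ⇌ leaving ligand + complex with four exchanged (K3 = 0.19, k3 = 0.0488 L mol⁻¹ s⁻¹)
    2 starting complex → homo dimer (k4 = 0.114 L mol⁻¹ s⁻¹)
    complex with two exchanged + incoming ligand ⇌ leaving ligand + complex with three exchanged (K5 = 0.75, k5 = 0.119 L mol⁻¹ s⁻¹)
    protic impurity + starting complex → quenched substrate (k6 = 1.77 L mol⁻¹ s⁻¹)

I asked first what the end state must be. The last exchange turns complex with three exchanged into complex with four exchanged, taking up one incoming ligand and freeing one leaving ligand. In oak its forward half-life alone, with the charged ligand, is 3.9 min, shorter than the 30 min run. So I took that step as balanced at the end. Its equilibrium constant is 0.19, and I multiplied it by the incoming charge: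

weight = 0.19 × 0.0600 M = 0.0114 M

I call this product the ligand weight. Balance then gives the share directly:

share = leaving ligand / (leaving ligand + weight × fraction of incoming ligand left)

So I needed the leaving ligand, and each one freed takes up one incoming ligand. In oak the protic impurity has a half-life of 0.33 min, shorter than the 1.4 min of starting complex by the first exchange. I therefore let the impurity consume its whole charge, which is half of the complex. I reckoned on 0.0100 M of survivors, with the dimer path not counted. In oak the second exchange has the longest forward half-life of the exchanges, 14 min, so I took it as the rate-limiting step. I therefore placed oak between one and two ligands freed per survivor:

one per survivor: leaving ligand 0.0100 M, share 51.3 %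
two per survivor: leaving ligand 0.0200 M, share 72.5 %

I committed to the upper part of that bracket for oak. In birch the incoming ligand arrives late, so I expected the dimer path to take more and the share to stand lowest. Elm and oak I could not part.

The forecast did part them. It gave 67.5 % for oak, 58 % for birch and 68 % for elm, and named elm highest. Its ground was “how much complex survives the early losses”.

The simulation gave 67.0 % for oak, 58.1 % for birch and 68.8 % for elm, so elm came highest.

The forecast held. In oak, 0.0163 M of leaving ligand with 72.8 % of the incoming charge left gives a balance share of 66.3 %, beside the 67.0 % found. Elm stood above birch by 11 percentage points, and the dimer path and the return of the last exchange acted together in that gap. Removing the dimer path cut it to 0.38 points, and removing the return cut it to 1.6 points. The neighbour of elm charged with 0.0025 M of protic impurity held 0.0220 M of leaving ligand and 63.3 % of its incoming charge. The weight gives 75.3 % there, and that flask read 76.0 %.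

All constants were set for the occasion; what happens was integrated by code.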